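**Retrosynthetic overview**

1. The target comes from BBr3 cleavage of its heptamethyl ether; the 4-methoxystyryl group is put on last by Suzuki–Miyaura coupling at the C6 triflate of the finished bis(dihydrobenzofuran).
2. Each furan ring is closed at its C2–O bond by acid (flanking phenol onto a 4-methoxybenzylic carbinol, trans); the ring of unit 2 is formed first, that of unit 1 second.
3. Each carbinol comes from a 1,2,2-triarylethylboronic ester, cut at two C–C bonds into one lithium alkenyl(4-methoxyphenyl)borate (made once from a single E-vinyl iodide and used in both rounds) and an aryl triflate (3,5-dimethoxyphenyl triflate for unit 2; the C6′ triflate of finished unit 2 for unit 1).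
4. The strategy rests on C2′–C3′ of the furan ring of unit 2 (and C2–C3 of unit 1): a pair of neighbouring sp3 carbons that together bear three aryl rings and a single oxygen, which is what aryl migration from boron and aryl delivery from palladium across an E-alkene leave behind once the C–B bond is oxidised.
5. Boron carries the ester of cis-1,2-dimethylacenaphthene-1,2-diol and not pinacol, because β-substituted alkenyl pinacol ate complexes are known to transfer the alkenyl group directly to palladium.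

Key step: step 8

Assumption: the (S,S)-planar-chiral antipode of the ferrocenyl bisphosphine is taken to give the (S) configuration at the diaryl carbon; the sense is to be checked on alcohol 14, and the antipodal ligand would be used in steps 8 and 14 if it proves opposite.

**Route**

Step 1
Reactants: 1 2,4,6-trihydroxybenzaldehyde
Product: 2 4-(benzyloxy)-2,6-dihydroxybenzaldehyde
Conditions: BnBr (1.0 equiv), NaHCO3, DMF, 40 °C
Reagents that add atoms: benzyl bromide BrCc1ccccc1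
Why: Williamson etherification with one equivalent of halide and a weak base should take the 4-hydroxyl, the most acidic one and the only one that does not flank the formyl group.

Step 2
Reactants: 2 4-(benzyloxy)-2,6-dihydroxybenzaldehyde
Product: 3 4-(benzyloxy)-2,6-bis(methoxymethoxy)benzaldehyde
Conditions: NaH, MOMCl, DMF, 0 °C → rt
Reagents that add atoms: chloromethyl methyl ether COCCl
Why: Full deprotonation with NaH breaks the hydrogen bond to the aldehyde, so both remaining phenols are alkylated (Williamson-type acetal ether formation) to a symmetrical product.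

Step 3
Reactants: 3 4-(benzyloxy)-2,6-bis(methoxymethoxy)benzaldehyde
Product: 4 5-(benzyloxy)-2-[(E)-2-iodoethenyl]-1,3-bis(methoxymethoxy)benzene
Conditions: CrCl2, CHI3, THF, 0 °C → rt
Reagents that add atoms: iodoform IC(I)I
Why: Takai olefination; the geminal dichromium species from CHI3 and divalent chromium adds to the aldehyde and eliminates to the E-iodoalkene, and the acetal and benzyl ethers are inert to CrCl2.

Step 4
Reactants: 5 acenaphthoquinone
Product: 6 cis-1,2-dimethyl-1,2-dihydroacenaphthylene-1,2-diol (meso)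
Conditions: AlMe3, toluene, 0 °C → rt; aqueous potassium sodium tartrate (KNaC4H4O6)
Reagents that add atoms: trimethylaluminium C[Al](C)C
Why: Double 1,2-addition of methyl to the 1,2-dione; the second methyl should enter anti to the bulky aluminium alkoxide and so give the cis diol, and any trans isomer is removed by crystallisation.

Step 5
Reactants: 6 cis-1,2-dimethyl-1,2-dihydroacenaphthylene-1,2-diol; 7 4-methoxyphenylboronic acid
Product: 8 4-methoxyphenylboronic acid ester of diol 6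
Conditions: MgSO4, CH2Cl2, rt
Reagents that add atoms: none
Why: Condensation of a boronic acid with a 1,2-diol to the cyclic boronic ester, driven by removal of water.

Step 6
Reactants: 9 3,5-dimethoxyphenol
Product: 10 3,5-dimethoxyphenyl trifluoromethanesulfonate
Conditions: Tf2O, pyridine, CH2Cl2, 0 °C
Reagents that add atoms: trifluoromethanesulfonic anhydride O=S(=O)(OS(=O)(=O)C(F)(F)F)C(F)(F)F
Why: O-sulfonylation of the phenol by triflic anhydride with pyridine as base.

Step 7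
Reactants: 4 5-(benzyloxy)-2-[(E)-2-iodoethenyl]-1,3-bis(methoxymethoxy)benzene; 8 4-methoxyphenylboronic acid ester of diol 6
Product: 12 lithium [(E)-2-[4-(benzyloxy)-2,6-bis(methoxymethoxy)phenyl]ethenyl](4-methoxyphenyl)borate of diol 6 (ate complex), via vinyllithium 11 (not isolated)
Conditions: 4, t-BuLi (2.0 equiv), Et2O, −78 °C; then 8, −78 °C → rt; Et2O removed in vacuo; the solid (it carries the LiI) is kept under argon at −30 °C; one batch sized for steps 8 and 14
Reagents that add atoms: tert-butyllithium [Li]C(C)(C)C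
Why: Iodine–lithium exchange (the second equivalent of t-BuLi destroys the tert-butyl iodide) gives the E-vinyllithium with retention of alkene geometry, and its addition to the trigonal boron of 8 gives the four-coordinate borate, a salt that should keep under argon in the absence of water, air and electrophiles.

Step 8
Reactants: 12 lithium alkenyl(4-methoxyphenyl)borate of diol 6; 10 3,5-dimethoxyphenyl trifluoromethanesulfonate
Product: 13 (1R,2S)-2-[4-(benzyloxy)-2,6-bis(methoxymethoxy)phenyl]-2-(3,5-dimethoxyphenyl)-1-(4-methoxyphenyl)ethylboronic acid ester of diol 6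
Conditions: 12 (first portion), Pd(OAc)2 (5 mol %), (S,S)-1,1′-bis[bis(3,5-dimethylphenyl)phosphino]-2,2′-bis[(R)-α-(dimethylamino)benzyl]ferrocene (6 mol %), 10, NaOTf, THF, 60 °C
Reagents that add atoms: none
Why: Proposed new method: the closest known reaction is the palladium-catalysed enantioselective conjunctive cross-coupling of β-alkyl-substituted alkenylboron ate complexes of this diol ester with aryl triflates, and the extension is to a β-aryl group with two ortho ether substituents. Oxidative addition of 10 to zerovalent palladium gives a cationic aryl–palladium species that binds the alkene of 12; the anisyl group then shifts from boron to the boron-bearing carbon anti to palladium, which ends on the benzylic carbon as a stabilised benzyl–palladium and forms the C–aryl bond by reductive elimination with retention. No ring is closed. The alkene face taken by palladium is set by the ferrocenyl bisphosphine and fixes the absolute configuration of both carbons, while the anti 1,2-shift on the E-alkene fixes their relative configuration as (1R,2S). The step needs the 1,2-shift to win over direct transfer of the alkenyl group to palladium, which the acenaphthenediol ester on boron is known to secure for β-substituted alkenyl groups. It also needs triflate and not halide on palladium, for which NaOTf is added against the iodide carried over from step 7.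

Step 9
Reactants: 13 (1R,2S)-triarylethylboronic ester
Product: 14 (1R,2S)-2-[4-(benzyloxy)-2,6-bis(methoxymethoxy)phenyl]-2-(3,5-dimethoxyphenyl)-1-(4-methoxyphenyl)ethanol
Conditions: H2O2 (30 %), NaOH (aq), THF, 0 °C → rt
Reagents that add atoms: hydrogen peroxide OO
Why: Oxidation of the C–B bond by hydroperoxide with 1,2-shift of carbon from boron to oxygen, which retains the configuration at the carbinol carbon; acetals and benzyl ether are stable to base.

Step 10
Reactants: 14 (1R,2S)-triarylethanol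
Product: 16 (2S,3S)-6-(benzyloxy)-3-(3,5-dimethoxyphenyl)-2-(4-methoxyphenyl)-2,3-dihydro-1-benzofuran-4-ol, via triol 15 (not isolated)
Conditions: HCl, MeOH/THF, 50 °C, dilute
Reagents that add atoms: none
Why: Acidic transacetalisation removes both methoxymethyl ethers and the 4-methoxybenzylic carbinol is displaced by a flanking phenol (cyclodehydration), reversibly, so the 2,3-trans ring should form by inversion or through the cation alike while the diaryl carbon is untouched; the two phenols are equivalent, so either closure gives the same product.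

Step 11
Reactants: 16 (2S,3S)-6-(benzyloxy)-3-(3,5-dimethoxyphenyl)-2-(4-methoxyphenyl)-2,3-dihydro-1-benzofuran-4-ol
Product: 17 (2S,3S)-6-(benzyloxy)-3-(3,5-dimethoxyphenyl)-4-methoxy-2-(4-methoxyphenyl)-2,3-dihydro-1-benzofuran
Conditions: MeI, K2CO3, DMF, rt
Reagents that add atoms: iodomethane CI
Why: Williamson methylation of the only free phenol.

Step 12
Reactants: 17 (2S,3S)-6-(benzyloxy)-3-(3,5-dimethoxyphenyl)-4-methoxy-2-(4-methoxyphenyl)-2,3-dihydro-1-benzofuran
Product: 18 (2S,3S)-3-(3,5-dimethoxyphenyl)-4-methoxy-2-(4-methoxyphenyl)-2,3-dihydro-1-benzofuran-6-ol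
Conditions: H2 (1 atm), Pd/C, EtOAc, rt, stopped after one equivalent of H2
Reagents that add atoms: none
Why: Hydrogenolysis of the aryl benzyl ether over palladium, which should be faster than cleavage of the ring benzylic C–O bond under these mild conditions.

Step 13
Reactants: 18 (2S,3S)-3-(3,5-dimethoxyphenyl)-4-methoxy-2-(4-methoxyphenyl)-2,3-dihydro-1-benzofuran-6-ol
Product: 19 (2S,3S)-3-(3,5-dimethoxyphenyl)-4-methoxy-2-(4-methoxyphenyl)-2,3-dihydro-1-benzofuran-6-yl trifluoromethanesulfonate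
Conditions: Tf2O, pyridine, CH2Cl2, 0 °C
Reagents that add atoms: trifluoromethanesulfonic anhydride O=S(=O)(OS(=O)(=O)C(F)(F)F)C(F)(F)F
Why: O-sulfonylation of the unhindered C6′ phenol gives the electrophile for the second coupling.

Step 14
Reactants: 12 lithium alkenyl(4-methoxyphenyl)borate of diol 6; 19 unit 2 aryl triflate
Product: 20 (1R,2S)-2-[4-(benzyloxy)-2,6-bis(methoxymethoxy)phenyl]-2-[(2S,3S)-3-(3,5-dimethoxyphenyl)-4-methoxy-2-(4-methoxyphenyl)-2,3-dihydro-1-benzofuran-6-yl]-1-(4-methoxyphenyl)ethylboronic acid ester of diol 6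
Conditions: 12 (second portion of the batch from step 7), Pd(OAc)2 (5 mol %), (S,S)-1,1′-bis[bis(3,5-dimethylphenyl)phosphino]-2,2′-bis[(R)-α-(dimethylamino)benzyl]ferrocene (6 mol %), 19, NaOTf, THF, 60 °C
Reagents that add atoms: none
Why: Proposed new method: the same extension as in step 8 of the known conjunctive cross-coupling of β-substituted alkenylboron ate complexes with aryl triflates, here with 19 as electrophile (oxidative addition, alkene binding, anti 1,2-shift of anisyl from boron to carbon, C–aryl reductive elimination with retention), the ligand on palladium and not the two remote centres of 19 deciding the alkene face so that the new pair is again (1R,2S).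

Step 15
Reactants: 20 (1R,2S)-boronic ester of unit 1
Product: 21 (1R,2S)-2-[4-(benzyloxy)-2,6-bis(methoxymethoxy)phenyl]-2-[(2S,3S)-3-(3,5-dimethoxyphenyl)-4-methoxy-2-(4-methoxyphenyl)-2,3-dihydro-1-benzofuran-6-yl]-1-(4-methoxyphenyl)ethanol
Conditions: H2O2 (30 %), NaOH (aq), THF, 0 °C → rt
Reagents that add atoms: hydrogen peroxide OO
Why: Stereoretentive oxidation of the C–B bond by hydroperoxide, as in step 9.

Step 16
Reactants: 21 (1R,2S)-ethanol of unit 1
Product: 23 (2S,3S)-6-(benzyloxy)-3-[(2S,3S)-3-(3,5-dimethoxyphenyl)-4-methoxy-2-(4-methoxyphenyl)-2,3-dihydro-1-benzofuran-6-yl]-2-(4-methoxyphenyl)-2,3-dihydro-1-benzofuran-4-ol, via triol 22 (not isolated)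
Conditions: HCl, MeOH/THF, 50 °C, dilute
Reagents that add atoms: none
Why: Acetal cleavage and cyclodehydration as in step 10 should give the second trans furan ring; the ring of unit 2 is already the stable trans isomer and re-forms as such if it opens under acid.

Step 17
Reactants: 23 phenol of the bis(dihydrobenzofuran)
Product: 24 (2S,3S)-6-(benzyloxy)-3-[(2S,3S)-3-(3,5-dimethoxyphenyl)-4-methoxy-2-(4-methoxyphenyl)-2,3-dihydro-1-benzofuran-6-yl]-4-methoxy-2-(4-methoxyphenyl)-2,3-dihydro-1-benzofuran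
Conditions: MeI, K2CO3, DMF, rt
Reagents that add atoms: iodomethane CI
Why: Williamson methylation of the only free phenol.

Step 18
Reactants: 24 benzyl ether of the bis(dihydrobenzofuran)
Product: 25 (2S,3S)-3-[(2S,3S)-3-(3,5-dimethoxyphenyl)-4-methoxy-2-(4-methoxyphenyl)-2,3-dihydro-1-benzofuran-6-yl]-4-methoxy-2-(4-methoxyphenyl)-2,3-dihydro-1-benzofuran-6-ol
Conditions: H2 (1 atm), Pd/C, EtOAc, rt, stopped after one equivalent of H2
Reagents that add atoms: none
Why: Hydrogenolysis of the aryl benzyl ether, done before the alkene is introduced, as in step 12.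

Step 19
Reactants: 25 C6 phenol of the bis(dihydrobenzofuran)
Product: 26 (2S,3S)-3-[(2S,3S)-3-(3,5-dimethoxyphenyl)-4-methoxy-2-(4-methoxyphenyl)-2,3-dihydro-1-benzofuran-6-yl]-4-methoxy-2-(4-methoxyphenyl)-2,3-dihydro-1-benzofuran-6-yl trifluoromethanesulfonate
Conditions: Tf2O, pyridine, CH2Cl2, 0 °C
Reagents that add atoms: trifluoromethanesulfonic anhydride O=S(=O)(OS(=O)(=O)C(F)(F)F)C(F)(F)F
Why: O-sulfonylation of the phenol, as in step 13.

Step 20
Reactants: 26 C6 triflate of the bis(dihydrobenzofuran); 27 (E)-2-(4-methoxyphenyl)ethenylboronic acid pinacol ester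
Product: 28 (2S,3S)-3-[(2S,3S)-3-(3,5-dimethoxyphenyl)-4-methoxy-2-(4-methoxyphenyl)-2,3-dihydro-1-benzofuran-6-yl]-4-methoxy-2-(4-methoxyphenyl)-6-[(E)-2-(4-methoxyphenyl)ethenyl]-2,3-dihydro-1-benzofuran
Conditions: Pd(PPh3)4, K3PO4, dioxane/H2O, 80 °C
Reagents that add atoms: none
Why: Suzuki–Miyaura coupling of an aryl triflate with an E-alkenylboronic ester, which keeps the alkene geometry.

Step 21
Reactants: 28 heptamethyl ether
Product: 29 (2S,3S)-3-[(2S,3S)-3-(3,5-dihydroxyphenyl)-4-hydroxy-2-(4-hydroxyphenyl)-2,3-dihydro-1-benzofuran-6-yl]-2-(4-hydroxyphenyl)-6-[(E)-2-(4-hydroxyphenyl)ethenyl]-2,3-dihydro-1-benzofuran-4-ol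
Conditions: BBr3 (excess), CH2Cl2, −78 °C → rt; MeOH/H2O quench
Reagents that add atoms: none
Why: Lewis-acid cleavage of all seven aryl methyl ethers (bromide attack on the methyl group of the boron-bound ether); the carbons C3 and C3′ are not involved, and a ring C–O bond that opens at the 4-oxybenzylic position should reclose to the stable trans ring.

**Compound list**

1 | 2,4,6-trihydroxybenzaldehyde | O=Cc1c(O)cc(O)cc1O | starting material
2 | 4-(benzyloxy)-2,6-dihydroxybenzaldehyde | O=Cc1c(O)cc(OCc2ccccc2)cc1O | intermediate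
3 | 4-(benzyloxy)-2,6-bis(methoxymethoxy)benzaldehyde | O=Cc1c(OCOC)cc(OCc2ccccc2)cc1OCOC | intermediate
4 | 5-(benzyloxy)-2-[(E)-2-iodoethenyl]-1,3-bis(methoxymethoxy)benzene | I/C=C/c1c(OCOC)cc(OCc2ccccc2)cc1OCOC | intermediate
5 | acenaphthoquinone | O=C1C(=O)c2cccc3cccc1c23 | starting material
6 | cis-1,2-dimethyl-1,2-dihydroacenaphthylene-1,2-diol (meso) | C[C@]1(O)[C@@](C)(O)c2cccc3cccc1c23 | intermediate
7 | 4-methoxyphenylboronic acid | COc1ccc(B(O)O)cc1 | starting material
8 | 4-methoxyphenylboronic acid ester of diol 6 | COc1ccc(B2O[C@]3(C)c4cccc5cccc(c45)[C@]3(C)O2)cc1 | intermediate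
9 | 3,5-dimethoxyphenol | COc1cc(O)cc(OC)c1 | starting material
10 | 3,5-dimethoxyphenyl trifluoromethanesulfonate | COc1cc(OC)cc(OS(=O)(=O)C(F)(F)F)c1 | intermediate
11 | (E)-2-[4-(benzyloxy)-2,6-bis(methoxymethoxy)phenyl]ethenyllithium | [Li]/C=C/c1c(OCOC)cc(OCc2ccccc2)cc1OCOC | intermediate
12 | lithium [(E)-2-[4-(benzyloxy)-2,6-bis(methoxymethoxy)phenyl]ethenyl](4-methoxyphenyl)borate of diol 6 (ate complex; configuration at boron immaterial) | [Li+].COc1ccc([B-]2(/C=C/c3c(OCOC)cc(OCc4ccccc4)cc3OCOC)O[C@]3(C)c4cccc5cccc(c45)[C@]3(C)O2)cc1 | intermediate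
13 | (1R,2S)-2-[4-(benzyloxy)-2,6-bis(methoxymethoxy)phenyl]-2-(3,5-dimethoxyphenyl)-1-(4-methoxyphenyl)ethylboronic acid ester of diol 6 | COc1ccc([C@H](B2O[C@]3(C)c4cccc5cccc(c45)[C@]3(C)O2)[C@@H](c2cc(OC)cc(OC)c2)c2c(OCOC)cc(OCc3ccccc3)cc2OCOC)cc1 | intermediate
14 | (1R,2S)-2-[4-(benzyloxy)-2,6-bis(methoxymethoxy)phenyl]-2-(3,5-dimethoxyphenyl)-1-(4-methoxyphenyl)ethanol | COc1ccc([C@H](O)[C@@H](c2cc(OC)cc(OC)c2)c2c(OCOC)cc(OCc3ccccc3)cc2OCOC)cc1 | intermediate
15 | 5-(benzyloxy)-2-[(1S,2R)-1-(3,5-dimethoxyphenyl)-2-hydroxy-2-(4-methoxyphenyl)ethyl]benzene-1,3-diol | COc1ccc([C@H](O)[C@@H](c2cc(OC)cc(OC)c2)c2c(O)cc(OCc3ccccc3)cc2O)cc1 | intermediate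
16 | (2S,3S)-6-(benzyloxy)-3-(3,5-dimethoxyphenyl)-2-(4-methoxyphenyl)-2,3-dihydro-1-benzofuran-4-ol | c1ccccc1COc1cc(O)c2c(c1)O[C@H](c1ccc(OC)cc1)[C@H]2c1cc(OC)cc(OC)c1 | intermediate
17 | (2S,3S)-6-(benzyloxy)-3-(3,5-dimethoxyphenyl)-4-methoxy-2-(4-methoxyphenyl)-2,3-dihydro-1-benzofuran | c1ccccc1COc1cc(OC)c2c(c1)O[C@H](c1ccc(OC)cc1)[C@H]2c1cc(OC)cc(OC)c1 | intermediate
18 | (2S,3S)-3-(3,5-dimethoxyphenyl)-4-methoxy-2-(4-methoxyphenyl)-2,3-dihydro-1-benzofuran-6-ol | Oc1cc(OC)c2c(c1)O[C@H](c1ccc(OC)cc1)[C@H]2c1cc(OC)cc(OC)c1 | intermediate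
19 | (2S,3S)-3-(3,5-dimethoxyphenyl)-4-methoxy-2-(4-methoxyphenyl)-2,3-dihydro-1-benzofuran-6-yl trifluoromethanesulfonate | O=S(=O)(Oc1cc(OC)c2c(c1)O[C@H](c1ccc(OC)cc1)[C@H]2c1cc(OC)cc(OC)c1)C(F)(F)F | intermediate
20 | (1R,2S)-2-[4-(benzyloxy)-2,6-bis(methoxymethoxy)phenyl]-2-[(2S,3S)-3-(3,5-dimethoxyphenyl)-4-methoxy-2-(4-methoxyphenyl)-2,3-dihydro-1-benzofuran-6-yl]-1-(4-methoxyphenyl)ethylboronic acid ester of diol 6 | COc1ccc([C@H](B2O[C@]3(C)c4cccc5cccc(c45)[C@]3(C)O2)[C@@H](c2cc(OC)c3c(c2)O[C@H](c2ccc(OC)cc2)[C@H]3c2cc(OC)cc(OC)c2)c2c(OCOC)cc(OCc3ccccc3)cc2OCOC)cc1 | intermediate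
21 | (1R,2S)-2-[4-(benzyloxy)-2,6-bis(methoxymethoxy)phenyl]-2-[(2S,3S)-3-(3,5-dimethoxyphenyl)-4-methoxy-2-(4-methoxyphenyl)-2,3-dihydro-1-benzofuran-6-yl]-1-(4-methoxyphenyl)ethanol | COc1ccc([C@H](O)[C@@H](c2cc(OC)c3c(c2)O[C@H](c2ccc(OC)cc2)[C@H]3c2cc(OC)cc(OC)c2)c2c(OCOC)cc(OCc3ccccc3)cc2OCOC)cc1 | intermediate
22 | 5-(benzyloxy)-2-[(1S,2R)-1-[(2S,3S)-3-(3,5-dimethoxyphenyl)-4-methoxy-2-(4-methoxyphenyl)-2,3-dihydro-1-benzofuran-6-yl]-2-hydroxy-2-(4-methoxyphenyl)ethyl]benzene-1,3-diol | COc1ccc([C@H](O)[C@@H](c2cc(OC)c3c(c2)O[C@H](c2ccc(OC)cc2)[C@H]3c2cc(OC)cc(OC)c2)c2c(O)cc(OCc3ccccc3)cc2O)cc1 | intermediate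
23 | (2S,3S)-6-(benzyloxy)-3-[(2S,3S)-3-(3,5-dimethoxyphenyl)-4-methoxy-2-(4-methoxyphenyl)-2,3-dihydro-1-benzofuran-6-yl]-2-(4-methoxyphenyl)-2,3-dihydro-1-benzofuran-4-ol | c1ccccc1COc1cc(O)c2c(c1)O[C@H](c1ccc(OC)cc1)[C@H]2c1cc(OC)c2c(c1)O[C@H](c1ccc(OC)cc1)[C@H]2c1cc(OC)cc(OC)c1 | intermediate
24 | (2S,3S)-6-(benzyloxy)-3-[(2S,3S)-3-(3,5-dimethoxyphenyl)-4-methoxy-2-(4-methoxyphenyl)-2,3-dihydro-1-benzofuran-6-yl]-4-methoxy-2-(4-methoxyphenyl)-2,3-dihydro-1-benzofuran | c1ccccc1COc1cc(OC)c2c(c1)O[C@H](c1ccc(OC)cc1)[C@H]2c1cc(OC)c2c(c1)O[C@H](c1ccc(OC)cc1)[C@H]2c1cc(OC)cc(OC)c1 | intermediate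
25 | (2S,3S)-3-[(2S,3S)-3-(3,5-dimethoxyphenyl)-4-methoxy-2-(4-methoxyphenyl)-2,3-dihydro-1-benzofuran-6-yl]-4-methoxy-2-(4-methoxyphenyl)-2,3-dihydro-1-benzofuran-6-ol | Oc1cc(OC)c2c(c1)O[C@H](c1ccc(OC)cc1)[C@H]2c1cc(OC)c2c(c1)O[C@H](c1ccc(OC)cc1)[C@H]2c1cc(OC)cc(OC)c1 | intermediate
26 | (2S,3S)-3-[(2S,3S)-3-(3,5-dimethoxyphenyl)-4-methoxy-2-(4-methoxyphenyl)-2,3-dihydro-1-benzofuran-6-yl]-4-methoxy-2-(4-methoxyphenyl)-2,3-dihydro-1-benzofuran-6-yl trifluoromethanesulfonate | O=S(=O)(Oc1cc(OC)c2c(c1)O[C@H](c1ccc(OC)cc1)[C@H]2c1cc(OC)c2c(c1)O[C@H](c1ccc(OC)cc1)[C@H]2c1cc(OC)cc(OC)c1)C(F)(F)F | intermediate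
27 | (E)-2-(4-methoxyphenyl)ethenylboronic acid pinacol ester | COc1ccc(/C=C/B2OC(C)(C)C(C)(C)O2)cc1 | starting material
28 | heptamethyl ether of the target | COc1ccc(/C=C/c2cc(OC)c3c(c2)O[C@H](c2ccc(OC)cc2)[C@H]3c2cc(OC)c3c(c2)O[C@H](c2ccc(OC)cc2)[C@H]3c2cc(OC)cc(OC)c2)cc1 | intermediate
29 | CNP0248228.2, (2S,3S)-3-[(2S,3S)-3-(3,5-dihydroxyphenyl)-4-hydroxy-2-(4-hydroxyphenyl)-2,3-dihydro-1-benzofuran-6-yl]-2-(4-hydroxyphenyl)-6-[(E)-2-(4-hydroxyphenyl)ethenyl]-2,3-dihydro-1-benzofuran-4-ol | Oc1ccc(/C=C/c2cc(O)c3c(c2)O[C@H](c2ccc(O)cc2)[C@H]3c2cc(O)c3c(c2)O[C@H](c2ccc(O)cc2)[C@H]3c2cc(O)cc(O)c2)cc1 | target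

**Step count and risks**

Total steps: 21. Longest linear sequence: 18 steps (steps 1 to 3, then steps 7 to 21).

Steps most likely to fail:

1. Step 8. The hindered β-aryl group may divert the ate complex into direct alkenyl transfer to palladium, slow the C–aryl bond formation at the crowded benzylic palladium, or leave the alkene faces poorly discriminated. The fallback uses known chemistry, enantioselective rhodium-carbene C–H insertion of a diaryldiazomethane followed by acid equilibration; it sets out from 2 and comes back at 16. Both flanking phenols of 2 are alkylated with 4-methoxybenzyl chloride (K2CO3, DMF) to give 4-(benzyloxy)-2,6-bis[(4-methoxybenzyl)oxy]benzaldehyde F1. 3,5-Dimethoxyphenylmagnesium bromide adds to give [4-(benzyloxy)-2,6-bis[(4-methoxybenzyl)oxy]phenyl](3,5-dimethoxyphenyl)methanol F2, and Dess–Martin periodinane oxidises this to the corresponding benzophenone F3. Hydrazine hydrate in hot butanol gives the hydrazone F4, and MnO2 oxidises it to the diaryldiazomethane F5. The antipode of dirhodium tetrakis[N-phthaloyl-(1-adamantyl)glycinate], Rh2(PTAD)4, that gives the 3S centre then turns F5, by carbene insertion into a benzylic C–H bond of one of the two equivalent 4-methoxybenzyl ethers, into the 2,3-cis compound (2R,3S)-6-(benzyloxy)-3-(3,5-dimethoxyphenyl)-4-[(4-methoxybenzyl)oxy]-2-(4-methoxyphenyl)-2,3-dihydro-1-benzofuran F6. Trifluoroacetic acid with pentamethylbenzene removes the remaining 4-methoxybenzyl ether and equilibrates C2 through the 4-methoxybenzylic cation to the trans isomer, which is 16.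

2. Step 14. The same diversion to direct alkenyl transfer may occur, the larger electrophile may add slowly to palladium or erode catalyst control of the alkene face, and the stored ate complex may have aged (a fresh batch by step 7 answers that last point). The fallback is the same known carbene-insertion chemistry; it sets out from 19 and comes back at 23. Miyaura borylation of 19 (bis(pinacolato)diboron, PdCl2(dppf), KOAc, dioxane) gives the C6′ pinacol boronate of unit 2 F7. Rhodium-catalysed 1,2-addition of F7 to aldehyde F1, made from 2 as in the first fallback ([Rh(OH)(cod)]2, cod = 1,5-cyclooctadiene, dioxane/H2O), gives the diarylmethanol F8, Dess–Martin periodinane gives the diaryl ketone F9, and hydrazine hydrate gives the hydrazone F10. MnO2 gives the diaryldiazomethane F11, and the same chiral dirhodium carboxylate closes the unit 1 ring as the 2,3-cis isomer, obtained as its 4-(4-methoxybenzyl) ether F12. Trifluoroacetic acid with pentamethylbenzene then removes that ether and equilibrates C2 to trans, which gives 23.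

3. Step 21. Exhaustive ether cleavage may be accompanied by Lewis-acid opening of the two benzylic ring C–O bonds and by cationic addition or oligomerisation at the electron-rich stilbene. The fallback moves ether cleavage ahead of alkene formation and finishes under mild base; it sets out from 26 and comes back at 29. BBr3 in CH2Cl2 cleaves the six methyl ethers of 26, the aryl triflate being inert, to give the hexahydroxy triflate F13. Acetic anhydride and pyridine give the hexaacetate triflate F14. Heck reaction with 4-acetoxystyrene (Pd(OAc)2, P(o-tol)3, Et3N, DMF, 90 °C) gives the heptaacetate of the target F15, and K2CO3 in methanol under nitrogen removes the acetates to give 29.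

**Further compounds**

F1 | step 8 | 4-(benzyloxy)-2,6-bis[(4-methoxybenzyl)oxy]benzaldehyde | O=Cc1c(OCc2ccc(OC)cc2)cc(OCc2ccccc2)cc1OCc1ccc(OC)cc1
F2 | step 8 | [4-(benzyloxy)-2,6-bis[(4-methoxybenzyl)oxy]phenyl](3,5-dimethoxyphenyl)methanol (racemic) | OC(c1cc(OC)cc(OC)c1)c1c(OCc2ccc(OC)cc2)cc(OCc2ccccc2)cc1OCc1ccc(OC)cc1
F3 | step 8 | [4-(benzyloxy)-2,6-bis[(4-methoxybenzyl)oxy]phenyl](3,5-dimethoxyphenyl)methanone | O=C(c1cc(OC)cc(OC)c1)c1c(OCc2ccc(OC)cc2)cc(OCc2ccccc2)cc1OCc1ccc(OC)cc1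
F4 | step 8 | hydrazone of ketone F3 | NN=C(c1cc(OC)cc(OC)c1)c1c(OCc2ccc(OC)cc2)cc(OCc2ccccc2)cc1OCc1ccc(OC)cc1
F5 | step 8 | [4-(benzyloxy)-2,6-bis[(4-methoxybenzyl)oxy]phenyl](3,5-dimethoxyphenyl)diazomethane | [N-]=[N+]=C(c1cc(OC)cc(OC)c1)c1c(OCc2ccc(OC)cc2)cc(OCc2ccccc2)cc1OCc1ccc(OC)cc1
F6 | step 8 | (2R,3S)-6-(benzyloxy)-3-(3,5-dimethoxyphenyl)-4-[(4-methoxybenzyl)oxy]-2-(4-methoxyphenyl)-2,3-dihydro-1-benzofuran | c1ccccc1COc1cc(OCc2ccc(OC)cc2)c2c(c1)O[C@@H](c1ccc(OC)cc1)[C@H]2c1cc(OC)cc(OC)c1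
F7 | step 14 | 2-[(2S,3S)-3-(3,5-dimethoxyphenyl)-4-methoxy-2-(4-methoxyphenyl)-2,3-dihydro-1-benzofuran-6-yl]-4,4,5,5-tetramethyl-1,3,2-dioxaborolane | CC1(C)OB(c2cc(OC)c3c(c2)O[C@H](c2ccc(OC)cc2)[C@H]3c2cc(OC)cc(OC)c2)OC1(C)C
F8 | step 14 | [4-(benzyloxy)-2,6-bis[(4-methoxybenzyl)oxy]phenyl][(2S,3S)-3-(3,5-dimethoxyphenyl)-4-methoxy-2-(4-methoxyphenyl)-2,3-dihydro-1-benzofuran-6-yl]methanol (both carbinol epimers) | OC(c1cc(OC)c2c(c1)O[C@H](c1ccc(OC)cc1)[C@H]2c1cc(OC)cc(OC)c1)c1c(OCc2ccc(OC)cc2)cc(OCc2ccccc2)cc1OCc1ccc(OC)cc1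
F9 | step 14 | [4-(benzyloxy)-2,6-bis[(4-methoxybenzyl)oxy]phenyl][(2S,3S)-3-(3,5-dimethoxyphenyl)-4-methoxy-2-(4-methoxyphenyl)-2,3-dihydro-1-benzofuran-6-yl]methanone | O=C(c1cc(OC)c2c(c1)O[C@H](c1ccc(OC)cc1)[C@H]2c1cc(OC)cc(OC)c1)c1c(OCc2ccc(OC)cc2)cc(OCc2ccccc2)cc1OCc1ccc(OC)cc1
F10 | step 14 | hydrazone of ketone F9 | NN=C(c1cc(OC)c2c(c1)O[C@H](c1ccc(OC)cc1)[C@H]2c1cc(OC)cc(OC)c1)c1c(OCc2ccc(OC)cc2)cc(OCc2ccccc2)cc1OCc1ccc(OC)cc1
F11 | step 14 | diaryldiazomethane from hydrazone F10 | [N-]=[N+]=C(c1cc(OC)c2c(c1)O[C@H](c1ccc(OC)cc1)[C@H]2c1cc(OC)cc(OC)c1)c1c(OCc2ccc(OC)cc2)cc(OCc2ccccc2)cc1OCc1ccc(OC)cc1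
F12 | step 14 | (2R,3S)-6-(benzyloxy)-3-[(2S,3S)-3-(3,5-dimethoxyphenyl)-4-methoxy-2-(4-methoxyphenyl)-2,3-dihydro-1-benzofuran-6-yl]-4-[(4-methoxybenzyl)oxy]-2-(4-methoxyphenyl)-2,3-dihydro-1-benzofuran | c1ccccc1COc1cc(OCc2ccc(OC)cc2)c2c(c1)O[C@@H](c1ccc(OC)cc1)[C@H]2c1cc(OC)c2c(c1)O[C@H](c1ccc(OC)cc1)[C@H]2c1cc(OC)cc(OC)c1
F13 | step 21 | (2S,3S)-3-[(2S,3S)-3-(3,5-dihydroxyphenyl)-4-hydroxy-2-(4-hydroxyphenyl)-2,3-dihydro-1-benzofuran-6-yl]-4-hydroxy-2-(4-hydroxyphenyl)-2,3-dihydro-1-benzofuran-6-yl trifluoromethanesulfonate | O=S(=O)(Oc1cc(O)c2c(c1)O[C@H](c1ccc(O)cc1)[C@H]2c1cc(O)c2c(c1)O[C@H](c1ccc(O)cc1)[C@H]2c1cc(O)cc(O)c1)C(F)(F)F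
F14 | step 21 | hexaacetate of triflate F13 | O=S(=O)(Oc1cc(OC(C)=O)c2c(c1)O[C@H](c1ccc(OC(C)=O)cc1)[C@H]2c1cc(OC(C)=O)c2c(c1)O[C@H](c1ccc(OC(C)=O)cc1)[C@H]2c1cc(OC(C)=O)cc(OC(C)=O)c1)C(F)(F)F
F15 | step 21 | heptaacetate of the target | CC(=O)Oc1ccc(/C=C/c2cc(OC(C)=O)c3c(c2)O[C@H](c2ccc(OC(C)=O)cc2)[C@H]3c2cc(OC(C)=O)c3c(c2)O[C@H](c2ccc(OC(C)=O)cc2)[C@H]3c2cc(OC(C)=O)cc(OC(C)=O)c2)cc1
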